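## Retrosynthetic overview

1. Target ⇒ late MnO2 oxidation of a primary allylic alcohol ⇒ double tigloylation of the C3 hydroxyl and of an (R)-1-hydroxyethyl group at C5. That carbinol comes from a C5 nitrile (methyllithium, then asymmetric transfer hydrogenation).
2. Dihydrofuran ring ⇒ cut O1–C7a: intramolecular addition–elimination of the C2 alkoxide of a free anti-triol on a C7a–F bond.
3. Enabling feature: O1 sits on C7a of the benzene ring, and C7a is para to C5. With C5 held at the nitrile oxidation level, C7a–F is an SNAr site, and of the three hydroxyls only the one on C2 reaches C7a through a five-membered ring (O1–C2–C3–C3a–C7a).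
4. Triol ⇒ ketal and silyl ether hydrolysis ⇒ Wittig methylenation ⇒ (S)-proline anti-aldol between 4-fluoro-3-formylbenzonitrile and 2,2-dimethyl-1,3-dioxan-5-one. The aldol sets C2 and C3 (anti, hence 2,3-trans) and brings C2, the vinyl carbon and the future formyl carbon in one piece.
5. Ring order: benzene ring bought; temporary 1,3-dioxane ring carried through steps 1–3 and opened in step 4; dihydrofuran ring closed in step 5.

Key step: step 5

Remark: both acyl groups are (E)-2-methylbut-2-enoyl (tigloyl), the C2 and C3 substituents are trans, and the stereocentres are (2R,3S) in the ring and (R) in the side chain.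

## Route

Step 1
Reactants: 1 4-fluoro-3-formylbenzonitrile; 2 2,2-dimethyl-1,3-dioxan-5-one
Product: 3 4-fluoro-3-[(S)-hydroxy[(4S)-2,2-dimethyl-5-oxo-1,3-dioxan-4-yl]methyl]benzonitrile
Conditions: (S)-proline (30 mol%), DMF, 4 °C
Reagents that add atoms: none
Why: Proline-catalysed direct aldol reaction (enamine catalysis), in which the ketone enamine should add to the Re face of the non-enolisable, electron-poor aldehyde through a chair-like transition state with the carboxylic acid hydrogen-bonded to the aldehyde oxygen, setting both stereocentres at once as the anti (4S,1'S) pair that becomes C2 and C3 of the target, any syn isomer being removed by chromatography.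

Step 2
Reactants: 3 4-fluoro-3-[(S)-hydroxy[(4S)-2,2-dimethyl-5-oxo-1,3-dioxan-4-yl]methyl]benzonitrile
Product: 4 4-fluoro-3-[(S)-[(4S)-2,2-dimethyl-5-oxo-1,3-dioxan-4-yl](triethylsilyloxy)methyl]benzonitrile
Conditions: Et3SiCl, imidazole, CH2Cl2, 0 °C to rt
Reagents that add atoms: chlorotriethylsilane, CC[Si](Cl)(CC)CC
Why: Standard silyl ether protection of the secondary alcohol, which blocks retro-aldol cleavage and alkoxide-triggered side reactions in the olefination that follows and touches no stereocentre.

Step 3
Reactants: 4 4-fluoro-3-[(S)-[(4S)-2,2-dimethyl-5-oxo-1,3-dioxan-4-yl](triethylsilyloxy)methyl]benzonitrile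
Product: 5 4-fluoro-3-[(S)-[(4R)-2,2-dimethyl-5-methylidene-1,3-dioxan-4-yl](triethylsilyloxy)methyl]benzonitrile
Conditions: Ph3PCH3Br, KOtBu, THF, 0 °C; then 4, −78 to 0 °C
Reagents that add atoms: methyltriphenylphosphonium bromide, [Br-].C[P+](c1ccccc1)(c1ccccc1)c1ccccc1
Why: Wittig methylenation, in which the non-stabilised ylide should add to the strongly electrophilic α,α'-dioxygenated ketone at low temperature faster than it deprotonates the hindered C4–H, so the configuration next to the carbonyl is kept (the descriptor changes from 4S to 4R by priority only) and the nitrile stays inert.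

Step 4
Reactants: 5 4-fluoro-3-[(S)-[(4R)-2,2-dimethyl-5-methylidene-1,3-dioxan-4-yl](triethylsilyloxy)methyl]benzonitrile
Product: 6 4-fluoro-3-[(1S,2R)-1,2,4-trihydroxy-3-methylidenebutyl]benzonitrile
Conditions: AcOH/H2O/THF (3:1:1), 45 °C
Reagents that add atoms: none
Why: Acid-catalysed hydrolysis of the isopropylidene ketal and of the triethylsilyl ether in one operation (acetal and silyl ether deprotection), under which the electron-poor benzylic and the allylic hydroxyls should not ionise, so both stereocentres stay as set.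

Step 5
Reactants: 6 4-fluoro-3-[(1S,2R)-1,2,4-trihydroxy-3-methylidenebutyl]benzonitrile
Product: 8 (2R,3S)-3-hydroxy-2-(3-hydroxyprop-1-en-2-yl)-2,3-dihydro-1-benzofuran-5-carbonitrile, via Meisenheimer adduct 7 (not isolated)
Conditions: KOtBu (1.5 equiv), THF (0.02 M), 0 °C to rt; aq. NH4Cl
Reagents that add atoms: none
Why: Deprotonation gives equilibrating potassium alkoxides of the triol; the C2 alkoxide adds to C7a, the fluorine-bearing ring carbon para to the C5 nitrile, to give the cyano-stabilised adduct 7, and loss of fluoride restores the benzene ring (addition–elimination, SNAr). The closest known reaction type is the base-mediated cyclisation of 2-(2-fluoroaryl)ethanols carrying a para electron-withdrawing group to 2,3-dihydrobenzofurans. The dihydrofuran ring O1–C2–C3–C3a–C7a closes in the 5-exo mode at an sp2 carbon, and it is the only ring the step forms. No stereocentre is created: neither the C2–O nor the C3–O bond is broken and neither carbon is acidic, so the anti relation from step 1 should be carried over unchanged as the 2,3-trans (2R,3S) pair. The step needs site selectivity among three free hydroxyls, and ring size alone secures it, since the C3 alkoxide could only reach a four-membered and the primary alkoxide a seven-membered ring, while hindered tert-butoxide should not compete intermolecularly at this dilution. The nitrile is non-enolisable and so keeps its full activating power under base, and fluoride is the best leaving group for the rate-limiting addition.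

Step 6
Reactants: 8 (2R,3S)-3-hydroxy-2-(3-hydroxyprop-1-en-2-yl)-2,3-dihydro-1-benzofuran-5-carbonitrile
Product: 9 (2R,3S)-2-[3-(tert-butyldimethylsilyloxy)prop-1-en-2-yl]-3-hydroxy-2,3-dihydro-1-benzofuran-5-carbonitrile
Conditions: TBSCl (1.05 equiv), imidazole, CH2Cl2, −20 to 0 °C
Reagents that add atoms: tert-butyldimethylsilyl chloride, CC(C)(C)[Si](C)(C)Cl
Why: Selective silylation of the primary allylic hydroxyl, which a bulky silyl chloride at low temperature should reach far faster than the hindered secondary benzylic hydroxyl at C3.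

Step 7
Reactants: 9 (2R,3S)-2-[3-(tert-butyldimethylsilyloxy)prop-1-en-2-yl]-3-hydroxy-2,3-dihydro-1-benzofuran-5-carbonitrile
Product: 11 1-[(2R,3S)-2-[3-(tert-butyldimethylsilyloxy)prop-1-en-2-yl]-3-hydroxy-2,3-dihydro-1-benzofuran-5-yl]ethan-1-one, via ketimine 10 (not isolated)
Conditions: MeLi (3 equiv), THF, −78 to 0 °C; then 10% aq. AcOH, THF, 0 °C
Reagents that add atoms: methyllithium, [Li]C; water, O
Why: Organolithium addition to a nitrile, in which the C3 hydroxyl is first masked as its lithium alkoxide, the N-lithio ketimine resists a second addition, and mild aqueous acid hydrolyses ketimine 10 to the methyl ketone without touching C2 or C3.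

Step 8
Reactants: 11 1-[(2R,3S)-2-[3-(tert-butyldimethylsilyloxy)prop-1-en-2-yl]-3-hydroxy-2,3-dihydro-1-benzofuran-5-yl]ethan-1-one
Product: 12 (2R,3S)-2-[3-(tert-butyldimethylsilyloxy)prop-1-en-2-yl]-5-[(1R)-1-hydroxyethyl]-2,3-dihydro-1-benzofuran-3-ol
Conditions: RuCl[(R,R)-TsDPEN](p-cymene) (2 mol%), HCO2H/Et3N (5:2), CH2Cl2, rt
Reagents that add atoms: none
Why: Noyori-type asymmetric transfer hydrogenation of an aryl methyl ketone, where the (R,R)-catalyst should deliver hydride through the six-membered metal–ligand bifunctional transition state to give the (R)-carbinol as it does with acetophenone, the catalyst overriding the remote C2/C3 centres and formic acid making the reduction irreversible.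

Step 9
Reactants: 12 (2R,3S)-2-[3-(tert-butyldimethylsilyloxy)prop-1-en-2-yl]-5-[(1R)-1-hydroxyethyl]-2,3-dihydro-1-benzofuran-3-ol; 13 tigloyl chloride, (E)-2-methylbut-2-enoyl chloride
Product: 14 (1R)-1-[(2R,3S)-2-[3-(tert-butyldimethylsilyloxy)prop-1-en-2-yl]-3-[(E)-2-methylbut-2-enoyloxy]-2,3-dihydro-1-benzofuran-5-yl]ethyl (E)-2-methylbut-2-enoate
Conditions: 13 (3 equiv, two of which are consumed), pyridine, DMAP (0.2 equiv), CH2Cl2, 0 °C to rt
Reagents that add atoms: tigloyl chloride (second equivalent of 13, for the second ester), ClC(=O)/C(C)=C/C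
Why: DMAP-catalysed acylation through the acylpyridinium ion should esterify both secondary benzylic hydroxyls with retention, one molecule of 13 being consumed at the C3 hydroxyl and a second at the side-chain carbinol, the weak base pyridine avoiding vinylketene formation from the acid chloride so that the (E) geometry of both acyl groups is kept.

Step 10
Reactants: 14 (1R)-1-[(2R,3S)-2-[3-(tert-butyldimethylsilyloxy)prop-1-en-2-yl]-3-[(E)-2-methylbut-2-enoyloxy]-2,3-dihydro-1-benzofuran-5-yl]ethyl (E)-2-methylbut-2-enoate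
Product: 15 (1R)-1-[(2R,3S)-2-(3-hydroxyprop-1-en-2-yl)-3-[(E)-2-methylbut-2-enoyloxy]-2,3-dihydro-1-benzofuran-5-yl]ethyl (E)-2-methylbut-2-enoate
Conditions: HF·pyridine, pyridine, THF, 0 °C to rt
Reagents that add atoms: none
Why: Fluoride-mediated cleavage of the primary silyl ether under pyridine-buffered conditions should leave both esters and the benzylic C–O bonds alone, acyl transfer to the freed hydroxyl being disfavoured because it would need a seven-membered transition state.

Step 11
Reactants: 15 (1R)-1-[(2R,3S)-2-(3-hydroxyprop-1-en-2-yl)-3-[(E)-2-methylbut-2-enoyloxy]-2,3-dihydro-1-benzofuran-5-yl]ethyl (E)-2-methylbut-2-enoate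
Product: 16 (1R)-1-[(2R,3S)-3-[(E)-2-methylbut-2-enoyloxy]-2-(3-oxoprop-1-en-2-yl)-2,3-dihydro-1-benzofuran-5-yl]ethyl (E)-2-methylbut-2-enoate
Conditions: MnO2 (activated, excess), CH2Cl2, rt
Reagents that add atoms: none
Why: Chemoselective oxidation of a primary allylic alcohol to the 2-substituted propenal on activated MnO2 under neutral heterogeneous conditions, which should not touch the esters, the conjugated alkenes or any stereocentre.

## Compound list

1 | 4-fluoro-3-formylbenzonitrile | N#Cc1ccc(F)c(C=O)c1 | starting material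
2 | 2,2-dimethyl-1,3-dioxan-5-one | CC1(C)OCC(=O)CO1 | starting material
3 | 4-fluoro-3-[(S)-hydroxy[(4S)-2,2-dimethyl-5-oxo-1,3-dioxan-4-yl]methyl]benzonitrile | CC1(C)OCC(=O)[C@@H](O1)[C@H](c2cc(C#N)ccc2F)O | intermediate
4 | 4-fluoro-3-[(S)-[(4S)-2,2-dimethyl-5-oxo-1,3-dioxan-4-yl](triethylsilyloxy)methyl]benzonitrile | CC1(C)OCC(=O)[C@@H](O1)[C@H](c2cc(C#N)ccc2F)O[Si](CC)(CC)CC | intermediate
5 | 4-fluoro-3-[(S)-[(4R)-2,2-dimethyl-5-methylidene-1,3-dioxan-4-yl](triethylsilyloxy)methyl]benzonitrile | CC1(C)OCC(=C)[C@@H](O1)[C@H](c2cc(C#N)ccc2F)O[Si](CC)(CC)CC | intermediate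
6 | 4-fluoro-3-[(1S,2R)-1,2,4-trihydroxy-3-methylidenebutyl]benzonitrile | C=C(CO)[C@@H](O)[C@H](c1cc(C#N)ccc1F)O | intermediate
7 | Meisenheimer adduct, potassium salt: cyano-stabilised cyclohexadienyl anion in which C7a carries both F and the new O1–C7a bond (configuration at C7a not defined) | [K+].N#C[C-]1C=CC2(F)O[C@H](C(=C)CO)[C@@H](O)C2=C1 | intermediate
8 | (2R,3S)-3-hydroxy-2-(3-hydroxyprop-1-en-2-yl)-2,3-dihydro-1-benzofuran-5-carbonitrile | C=C(CO)[C@H]1Oc2ccc(C#N)cc2[C@@H]1O | intermediate
9 | (2R,3S)-2-[3-(tert-butyldimethylsilyloxy)prop-1-en-2-yl]-3-hydroxy-2,3-dihydro-1-benzofuran-5-carbonitrile | C=C(CO[Si](C)(C)C(C)(C)C)[C@H]1Oc2ccc(C#N)cc2[C@@H]1O | intermediate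
10 | (2R,3S)-2-[3-(tert-butyldimethylsilyloxy)prop-1-en-2-yl]-5-(1-iminoethyl)-2,3-dihydro-1-benzofuran-3-ol (ketimine) | C=C(CO[Si](C)(C)C(C)(C)C)[C@H]1Oc2ccc(C(C)=N)cc2[C@@H]1O | intermediate
11 | 1-[(2R,3S)-2-[3-(tert-butyldimethylsilyloxy)prop-1-en-2-yl]-3-hydroxy-2,3-dihydro-1-benzofuran-5-yl]ethan-1-one | C=C(CO[Si](C)(C)C(C)(C)C)[C@H]1Oc2ccc(C(C)=O)cc2[C@@H]1O | intermediate
12 | (2R,3S)-2-[3-(tert-butyldimethylsilyloxy)prop-1-en-2-yl]-5-[(1R)-1-hydroxyethyl]-2,3-dihydro-1-benzofuran-3-ol | C=C(CO[Si](C)(C)C(C)(C)C)[C@H]1Oc2ccc([C@@H](C)O)cc2[C@@H]1O | intermediate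
13 | tigloyl chloride, (E)-2-methylbut-2-enoyl chloride | ClC(=O)/C(C)=C/C | starting material
14 | (1R)-1-[(2R,3S)-2-[3-(tert-butyldimethylsilyloxy)prop-1-en-2-yl]-3-[(E)-2-methylbut-2-enoyloxy]-2,3-dihydro-1-benzofuran-5-yl]ethyl (E)-2-methylbut-2-enoate | C=C(CO[Si](C)(C)C(C)(C)C)[C@H]1Oc2ccc([C@@H](C)OC(=O)/C(C)=C/C)cc2[C@@H]1OC(=O)/C(C)=C/C | intermediate
15 | (1R)-1-[(2R,3S)-2-(3-hydroxyprop-1-en-2-yl)-3-[(E)-2-methylbut-2-enoyloxy]-2,3-dihydro-1-benzofuran-5-yl]ethyl (E)-2-methylbut-2-enoate | C=C(CO)[C@H]1Oc2ccc([C@@H](C)OC(=O)/C(C)=C/C)cc2[C@@H]1OC(=O)/C(C)=C/C | intermediate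
16 | (1R)-1-[(2R,3S)-3-[(E)-2-methylbut-2-enoyloxy]-2-(3-oxoprop-1-en-2-yl)-2,3-dihydro-1-benzofuran-5-yl]ethyl (E)-2-methylbut-2-enoate | C=C(C=O)[C@H]1Oc2ccc([C@@H](C)OC(=O)/C(C)=C/C)cc2[C@@H]1OC(=O)/C(C)=C/C | target

## Step count and risks

Total step count: 11. Longest linear sequence: 11 steps (from 1 to 16).

Steps most likely to fail:

Step 3 (Wittig methylenation). The basic ylide may enolise the ketone towards C4, which would erode the configuration of the future C2, or expel the β-silyloxy group by elimination. The fallback sets out from 4 and replaces the ylide by a non-basic two-stage Peterson olefination. Addition of the organocerium reagent made from Me3SiCH2Li and CeCl3 (THF, −78 °C) should give the tertiary β-hydroxysilane 4-fluoro-3-[(S)-[(4S)-5-hydroxy-2,2-dimethyl-5-(trimethylsilylmethyl)-1,3-dioxan-4-yl](triethylsilyloxy)methyl]benzonitrile F1 as a mixture of epimers at the new carbinol carbon. KH in THF should then bring about syn-elimination of the silanolate from either epimer, and the route is rejoined at 5.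

Step 9 (double tigloylation). Acylation at the hindered C3 hydroxyl may stay incomplete, the acid chloride may isomerise under base through a vinylketene to deconjugated or (Z) esters, and forcing conditions may ionise the benzylic C3–O bond towards the benzofuran. The fallback sets out from 11 and installs the two esters one at a time with carboxylic acid activation in place of the acid chloride. Yamaguchi esterification of the single hydroxyl of 11 (tiglic acid, 2,4,6-trichlorobenzoyl chloride, Et3N, then DMAP, toluene) should give (2R,3S)-5-acetyl-2-[3-(tert-butyldimethylsilyloxy)prop-1-en-2-yl]-2,3-dihydro-1-benzofuran-3-yl (E)-2-methylbut-2-enoate F2. Transfer hydrogenation with RuCl[(R,R)-TsDPEN](p-cymene) in HCO2H/Et3N, which leaves the conjugated ester alone, should give (2R,3S)-2-[3-(tert-butyldimethylsilyloxy)prop-1-en-2-yl]-5-[(1R)-1-hydroxyethyl]-2,3-dihydro-1-benzofuran-3-yl (E)-2-methylbut-2-enoate F3. Steglich esterification of the unhindered side-chain carbinol (tiglic acid, EDC·HCl, DMAP, CH2Cl2) rejoins the route at 14.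

Step 7 (methyllithium addition to the nitrile). Addition to an electron-rich nitrile that carries a neighbouring lithium alkoxide may be sluggish, ring metalation or attack at silicon may compete, and the silyl ether may be lost during ketimine hydrolysis. The fallback sets out from 9 and builds the carbinol by C–C bond formation instead of ketone reduction. Partial reduction with diisobutylaluminium hydride (CH2Cl2, −78 °C; aqueous potassium sodium tartrate work-up) should give (2R,3S)-2-[3-(tert-butyldimethylsilyloxy)prop-1-en-2-yl]-3-hydroxy-2,3-dihydro-1-benzofuran-5-carbaldehyde F4. Catalytic enantioselective methyl transfer follows (Me2Zn, Ti(OiPr)4, toluene, −20 °C, with the enantiomer of trans-1,2-bis(trifluoromethanesulfonamido)cyclohexane that directs the methyl group to the Re face of the aldehyde). It should set the (R)-carbinol directly, and the route is rejoined at 12.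

## Further compounds

F1 | step 3 | 4-fluoro-3-[(S)-[(4S)-5-hydroxy-2,2-dimethyl-5-(trimethylsilylmethyl)-1,3-dioxan-4-yl](triethylsilyloxy)methyl]benzonitrile (epimers at C5) | CC1(C)OCC(O)(C[Si](C)(C)C)[C@@H](O1)[C@H](c2cc(C#N)ccc2F)O[Si](CC)(CC)CC
F2 | step 9 | (2R,3S)-5-acetyl-2-[3-(tert-butyldimethylsilyloxy)prop-1-en-2-yl]-2,3-dihydro-1-benzofuran-3-yl (E)-2-methylbut-2-enoate | C=C(CO[Si](C)(C)C(C)(C)C)[C@H]1Oc2ccc(C(C)=O)cc2[C@@H]1OC(=O)/C(C)=C/C
F3 | step 9 | (2R,3S)-2-[3-(tert-butyldimethylsilyloxy)prop-1-en-2-yl]-5-[(1R)-1-hydroxyethyl]-2,3-dihydro-1-benzofuran-3-yl (E)-2-methylbut-2-enoate | C=C(CO[Si](C)(C)C(C)(C)C)[C@H]1Oc2ccc([C@@H](C)O)cc2[C@@H]1OC(=O)/C(C)=C/C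
F4 | step 7 | (2R,3S)-2-[3-(tert-butyldimethylsilyloxy)prop-1-en-2-yl]-3-hydroxy-2,3-dihydro-1-benzofuran-5-carbaldehyde | C=C(CO[Si](C)(C)C(C)(C)C)[C@H]1Oc2ccc(C=O)cc2[C@@H]1O
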